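Everything rests on cutting ring B at C9–C10 and C7–C8. Ring A carries its oxygen at C2, two bonds around the ring from C10, and only C11 separates C9 from that oxygen. An ester with C11 as its carbonyl can therefore hold a C8≡C9 alkyne on the 2α oxygen of a ring A dienol. One thermal intramolecular Diels–Alder reaction then closes ring B and a bridging δ-lactone, makes both skeletal bonds and sets the quaternary C10 from the enzymatically made carbinol. The precursor is the (R)-3,5,5-trimethyl-4-vinylcyclohex-3-enyl ester of a 4-silyloxybut-2-ynoic acid; its C17 oxygen later steers a reductive alkene transposition to C8(17).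

Key step: step 9

Remarks on the chemistry:
- Labdane numbering is used from compound 12 on: ring A = C1–C5 and C10; ring B = C5–C10; C11 on C9; C17 on C8; C20 on C10; α is the face opposite C20.
- The C17 oxygen is carried as a triisopropylsilyl ether, not a smaller silyl ether. If the silyl group were lost at the γ-silyloxy enoate stage (heat, methoxide), the C17 oxygen would close irreversibly onto C11 as a butenolide and the C11/C17 differentiation would be gone.
- The tether needs the 2α (R) carbinol, whereas the target is 2β; C2 is therefore inverted through the ketone in steps 12 and 13.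

Step 1
Reactants: 1 ketoisophorone (2,6,6-trimethylcyclohex-2-ene-1,4-dione)
Product: 3 (4R,6R)-actinol [(4R,6R)-4-hydroxy-2,2,6-trimethylcyclohexan-1-one], via (6R)-levodione 2 (not isolated)
Conditions: Old Yellow Enzyme 2 (ene-reductase), NADP+ (cat.), glucose, glucose dehydrogenase, phosphate buffer pH 7, 30 °C; then levodione reductase, NAD+ (cat.), same pot
Reagents that add atoms: none
Why: The ene-reductase reduces the enone C=C bond to (6R)-levodione and the levodione reductase then reduces only the unhindered C4 ketone from one face to the 4R carbinol (known two-enzyme asymmetric reduction), which is the future 2α oxygen.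

Step 2
Reactants: 3 (4R,6R)-actinol
Product: 4 (4R,6R)-4-(tert-butyldimethylsilyloxy)-2,2,6-trimethylcyclohexan-1-one
Conditions: TBSCl, imidazole, DMF, 23 °C
Reagents that add atoms: tert-butyldimethylsilyl chloride, CC(C)(C)[Si](C)(C)Cl
Why: Imidazole-promoted silylation of the unhindered secondary alcohol masks the hydroxyl for the enolisation that follows and touches no stereocentre.

Step 3
Reactants: 4 (4R,6R)-4-(tert-butyldimethylsilyloxy)-2,2,6-trimethylcyclohexan-1-one
Product: 5 (R)-4-(tert-butyldimethylsilyloxy)-2,6,6-trimethylcyclohex-1-en-1-yl trifluoromethanesulfonate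
Conditions: KN(SiMe3)2, THF, −78 °C; PhNTf2, −78 → 0 °C
Reagents that add atoms: N-phenylbis(trifluoromethanesulfonimide), O=S(=O)(N(c1ccccc1)S(=O)(=O)C(F)(F)F)C(F)(F)F
Why: The ketone can enolise only toward the methyl-bearing carbon because the other α-carbon is quaternary, so O-sulfonylation of the potassium enolate (enol triflate formation) gives a single triflate, erasing the C6 stereocentre and leaving the silyloxy carbon untouched.

Step 4
Reactants: 5 (R)-4-(tert-butyldimethylsilyloxy)-2,6,6-trimethylcyclohex-1-en-1-yl trifluoromethanesulfonate; 6 tributyl(vinyl)stannane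
Product: 7 (R)-tert-butyldimethyl[(3,5,5-trimethyl-4-vinylcyclohex-3-en-1-yl)oxy]silane
Conditions: Pd(PPh3)4 (5 mol %), LiCl, THF, 65 °C
Reagents that add atoms: none
Why: Stille coupling of an enol triflate with a vinylstannane (zerovalent palladium, chloride-assisted transmetalation) is established for 2,6,6-trimethylcyclohexenyl triflates and gives the 1,3-diene without moving the ring alkene.

Step 5
Reactants: 7 (R)-tert-butyldimethyl[(3,5,5-trimethyl-4-vinylcyclohex-3-en-1-yl)oxy]silane
Product: 8 (R)-3,5,5-trimethyl-4-vinylcyclohex-3-en-1-ol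
Conditions: Bu4NF, THF, 23 °C
Reagents that add atoms: none
Why: Fluoride-induced desilylation frees the carbinol under non-acidic conditions that spare the acid-sensitive diene.

Step 6
Reactants: 9 propargyl alcohol
Product: 10 triisopropyl(prop-2-yn-1-yloxy)silane
Conditions: TIPSCl, imidazole, CH2Cl2, 23 °C
Reagents that add atoms: triisopropylsilyl chloride, CC(C)[Si](Cl)(C(C)C)C(C)C
Why: Silylation of the primary alcohol is routine, and the bulky triisopropylsilyl group is chosen to survive heat, methoxide and hydride later on.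

Step 7
Reactants: 10 triisopropyl(prop-2-yn-1-yloxy)silane
Product: 11 4-(triisopropylsilyloxy)but-2-ynoic acid
Conditions: n-BuLi, THF, −78 °C; CO2; then cold 1 M HCl to pH 3
Reagents that add atoms: carbon dioxide, O=C=O
Why: Deprotonation of the terminal alkyne and carboxylation of the lithium acetylide is the standard route to 2-alkynoic acids, and the bulky silyl ether survives the brief cold acidification.

Step 8
Reactants: 8 (R)-3,5,5-trimethyl-4-vinylcyclohex-3-en-1-ol; 11 4-(triisopropylsilyloxy)but-2-ynoic acid
Product: 12 (R)-3,5,5-trimethyl-4-vinylcyclohex-3-en-1-yl 4-(triisopropylsilyloxy)but-2-ynoate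
Conditions: DCC, DMAP (10 mol %), CH2Cl2, 0 → 23 °C
Reagents that add atoms: none
Why: Steglich esterification forms the acyl–oxygen bond without touching the C–O bond of the carbinol, so the R configuration (future 2α oxygen) is retained.

Step 9
Reactants: 12 (R)-3,5,5-trimethyl-4-vinylcyclohex-3-en-1-yl 4-(triisopropylsilyloxy)but-2-ynoate
Product: 13 tricyclic lactone: 4,4,10β-trimethyl-Δ5,Δ8-octalin with CH2OSi(i-Pr)3 (C17) on C8 and the C9 carboxyl carbon (C11) lactonised onto the 2α oxygen
Conditions: o-dichlorobenzene (0.01 M), BHT (0.1 equiv), 180 °C, sealed tube, Ar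
Reagents that add atoms: none
Why: On heating, the ester reaches its s-cis rotamer with the C2–O bond axial on the ring A half-chair, which places C8≡C9 over the s-cis C10=C5–C6=C7 diene, and a concerted suprafacial [4+2] cycloaddition forms C9–C10 and C7–C8 (type 1 intramolecular Diels–Alder reaction; closest precedents are thermal cyclisations of dienyl 2-alkynoates and intermolecular additions of acetylenic esters to 2,6,6-trimethyl-1-vinylcyclohexenes). Ring B closes as the six-membered cycloadduct ring, a 1,4-cyclohexadiene with C5=C6 and C8=C9, and the δ-lactone closes as the tether ring C10–C1–C2–O–C11–C9 through the same C9–C10 bond, bridging ring A 1,3-diaxially as a 2-oxabicyclo[3.3.1]nonan-3-one. The only new stereocentre, C10, is controlled by the C2 carbinol: the four-atom tether can deliver C9 only to the ring A face that bears the 2α oxygen, so C20 is left β. Regiochemistry (C9 to C10, not to C7) is fixed because the tether cannot span to the vinyl terminus, and the 1,4-diene product cannot react again. The step needs the cycloaddition to outpace the 1,5-hydrogen shift from C20 into the diene and radical polymerisation of the ynoate, which high dilution, BHT and the inductive activation of the alkyne by the ester and the C17 oxygen are chosen to secure.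

Step 10
Reactants: 13 tricyclic lactone
Product: 14 methyl 2α-hydroxy-4,4,10β-trimethyl-8-[(triisopropylsilyloxy)methyl]-Δ5,Δ8-octalin-9-carboxylate (C11 = ester carbon)
Conditions: NaOMe (0.2 equiv), MeOH, 0 → 23 °C; AcOH quench
Reagents that add atoms: methanol, CO
Why: Methoxide transesterifies the strained bridged δ-lactone to the open hydroxy methyl ester (lactone methanolysis), which must precede hydrogenation because the intact bridge would allow only a cis ring fusion.

Step 11
Reactants: 14 diene hydroxy ester
Product: 15 methyl 2α-hydroxy-5α-H-4,4,10β-trimethyl-8-[(triisopropylsilyloxy)methyl]-Δ8-octalin-9-carboxylate (trans ring fusion)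
Conditions: H2 (3 atm), 10% Pd/C, EtOAc, 23 °C
Reagents that add atoms: none
Why: Heterogeneous hydrogenation reduces only the trisubstituted C5=C6 alkene (the tetrasubstituted, ester-conjugated C8=C9 alkene is inert) and delivers hydrogen to the α face of C5, anti to the angular C20 methyl, giving the trans ring fusion as known for the analogous diester cycloadducts of the drimane series.

Step 12
Reactants: 15 trans-fused hydroxy ester
Product: 16 methyl 2-oxo-5α-H-4,4,10β-trimethyl-8-[(triisopropylsilyloxy)methyl]-Δ8-octalin-9-carboxylate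
Conditions: Dess–Martin periodinane, CH2Cl2, 23 °C
Reagents that add atoms: none
Why: Dess–Martin oxidation converts the 2α carbinol, whose configuration served only to direct the cycloaddition, into the C2 ketone without touching the enoate or the silyl ether.

Step 13
Reactants: 16 keto ester
Product: 17 diol: 2β-hydroxy, C11 hydroxymethyl on C9, C17 CH2OSi(i-Pr)3 on C8, Δ8, 5α-H, 10β-methyl
Conditions: i-Bu2AlH (5 equiv), CH2Cl2, −78 → 0 °C; aq. potassium sodium tartrate
Reagents that add atoms: none
Why: i-Bu2AlH reduces the enoate 1,2 to the C11 allylic alcohol and the C2 ketone to the axial 2β alcohol, because hydride can reach that carbonyl only from the α face, the β face being screened by the syn-axial C20 and 4β methyl groups (hydride reduction of a hindered cyclohexanone, as for 11-oxo steroids).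

Step 14
Reactants: 17 diol
Product: 18 enal: C11 aldehyde on C9, 2β-hydroxy, C17 CH2OSi(i-Pr)3, Δ8
Conditions: MnO2 (activated, excess), CH2Cl2, 23 °C
Reagents that add atoms: none
Why: Activated MnO2 oxidises only the allylic C11 alcohol to the enal and leaves the saturated, hindered 2β alcohol alone (chemoselective allylic oxidation).

Step 15
Reactants: 18 enal
Product: 19 diene: vinyl group (C11=C12) on C9, 2β-hydroxy, C17 CH2OSi(i-Pr)3, Δ8
Conditions: Ph3PCH3Br, KOt-Bu, THF, 0 → 23 °C
Reagents that add atoms: methyltriphenylphosphonium bromide, C[P+](c1ccccc1)(c1ccccc1)c1ccccc1.[Br-]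
Why: Wittig methylenation of the aldehyde with an excess of the unstabilised ylide installs C12 as a vinyl group on C9, the free hindered hydroxyl merely consuming base.

Step 16
Reactants: 20 methyl but-2-ynoate
Product: 21 methyl (Z)-3-iodobut-2-enoate
Conditions: NaI, AcOH, 115 °C
Reagents that add atoms: sodium iodide, [Na+].[I-]
Why: Hydroiodination of the ynoate with NaI in acetic acid proceeds by anti addition of HI and gives the (Z)-β-iodo enoate, a known stereoselective route to this building block.

Step 17
Reactants: 19 diene; 21 methyl (Z)-3-iodobut-2-enoate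
Product: 23 methyl (13Z)-2β-hydroxy-17-(triisopropylsilyloxy)labda-8,13-dien-15-oate, via C12 9-BBN borane 22 (not isolated)
Conditions: 9-BBN (2 equiv), THF, 0 → 23 °C; then 21, PdCl2(dppf) (5 mol %; dppf = 1,1'-bis(diphenylphosphino)ferrocene), AsPh3, Cs2CO3, DMF/H2O, 23 °C
Reagents that add atoms: none
Why: 9-BBN adds only to the terminal vinyl group and places boron on C12 (the tetrasubstituted C8=C9 alkene is inert), and the B-alkyl Suzuki–Miyaura coupling with the vinyl iodide retains the alkene geometry, so the chain ends up cis to the ester (13Z); 22 is drawn with the hindered hydroxyl free, and any O–B bond formed there is cleaved in the aqueous coupling medium.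

Step 18
Reactants: 23 silyl ether ester
Product: 24 methyl (13Z)-2β,17-dihydroxylabda-8,13-dien-15-oate
Conditions: Bu4NF, THF, 23 °C
Reagents that add atoms: none
Why: Fluoride-induced desilylation releases the primary allylic C17 alcohol and leaves the methyl enoate and the hindered 2β alcohol unchanged.

Step 19
Reactants: 24 allylic alcohol
Product: 28 methyl (13Z)-2β-hydroxylabda-8(17),13-dien-15-oate, via C17 sulfonylhydrazone adduct 25 (not isolated), via C17 sulfonylhydrazine 26 (not isolated), via allylic diazene 27 (not isolated)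
Conditions: IPNBSH (N-isopropylidene-N'-2-nitrobenzenesulfonylhydrazine), PPh3, DEAD, THF, 0 → 23 °C; then CF3CH2OH/H2O (1:1), 23 °C
Reagents that add atoms: none
Why: Mitsunobu displacement of the primary allylic hydroxyl by the sulfonyl hydrazone, hydrolysis and loss of sulfinic acid give the monoalkyl diazene, whose retro-ene loss of N2 (allylic diazene rearrangement, a reductive 1,3-transposition) moves the alkene to C8(17) and delivers hydrogen to C9 on the α face, anti to the axial C20 methyl, leaving C11 equatorial and β.

Step 20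
Reactants: 28 methyl ester
Product: 29 (13Z)-2β-hydroxylabda-8(17),13-dien-15-oic acid
Conditions: LiOH, THF/MeOH/H2O, 45 °C; then 1 M HCl to pH 4, 0 °C
Reagents that add atoms: lithium hydroxide, [Li+].[OH-]
Why: Saponification of the methyl ester gives the acid, and the conjugated Z alkene has no low-energy path to isomerise under these conditions.

Step 21
Reactants: 29 hydroxy acid
Product: 31 (13Z)-2β-acetoxylabda-8(17),13-dien-15-oic acid (2R,5S,9S,10S; CNP0255148.1), via mixed acetic anhydride 30 (not isolated)
Conditions: Ac2O, pyridine, DMAP (10 mol %), 23 °C; then H2O/pyridine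
Reagents that add atoms: acetic anhydride, CC(=O)OC(C)=O
Why: DMAP-catalysed O-acetylation esterifies the axial 2β hydroxyl with retention while the carboxyl is held as a mixed anhydride, which aqueous pyridine cleaves at the more electrophilic acetyl carbonyl to return the acid, pyridine being too weak a base to enolise the enoyl group.

Compound list
1 | ketoisophorone | CC1=CC(=O)CC(C)(C)C1=O | starting material
2 | (6R)-levodione | C[C@@H]1CC(=O)CC(C)(C)C1=O | intermediate
3 | (4R,6R)-actinol | C[C@@H]1C[C@@H](O)CC(C)(C)C1=O | intermediate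
4 | (4R,6R)-4-(tert-butyldimethylsilyloxy)-2,2,6-trimethylcyclohexan-1-one | C[C@@H]1C[C@@H](O[Si](C)(C)C(C)(C)C)CC(C)(C)C1=O | intermediate
5 | (R)-4-(tert-butyldimethylsilyloxy)-2,6,6-trimethylcyclohex-1-en-1-yl trifluoromethanesulfonate | FC(F)(F)S(=O)(=O)OC1=C(C)C[C@@H](O[Si](C)(C)C(C)(C)C)CC1(C)C | intermediate
6 | tributyl(vinyl)stannane | C=C[Sn](CCCC)(CCCC)CCCC | starting material
7 | (R)-tert-butyldimethyl[(3,5,5-trimethyl-4-vinylcyclohex-3-en-1-yl)oxy]silane | C=CC1=C(C)C[C@@H](O[Si](C)(C)C(C)(C)C)CC1(C)C | intermediate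
8 | (R)-3,5,5-trimethyl-4-vinylcyclohex-3-en-1-ol | C=CC1=C(C)C[C@@H](O)CC1(C)C | intermediate
9 | propargyl alcohol | C#CCO | starting material
10 | triisopropyl(prop-2-yn-1-yloxy)silane | C#CCO[Si](C(C)C)(C(C)C)C(C)C | intermediate
11 | 4-(triisopropylsilyloxy)but-2-ynoic acid | OC(=O)C#CCO[Si](C(C)C)(C(C)C)C(C)C | intermediate
12 | (R)-3,5,5-trimethyl-4-vinylcyclohex-3-en-1-yl 4-(triisopropylsilyloxy)but-2-ynoate | C=CC1=C(C)C[C@@H](OC(=O)C#CCO[Si](C(C)C)(C(C)C)C(C)C)CC1(C)C | intermediate
13 | tricyclic lactone (C5=C6, C8=C9; C11 carbonyl bridging C9 and the 2α oxygen; C17 OTIPS; 10β-Me) | CC(C)[Si](C(C)C)(C(C)C)OCC1=C2C(=O)O[C@H]3CC(C)(C)C(=CC1)[C@]2(C)C3 | intermediate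
14 | diene hydroxy ester (C11 CO2Me, 2α-OH, C17 OTIPS, Δ5, Δ8) | CC(C)[Si](C(C)C)(C(C)C)OCC1=C(C(=O)OC)[C@@]2(C)C[C@@H](O)CC(C)(C)C2=CC1 | intermediate
15 | trans-fused hydroxy ester (5α-H, 2α-OH, Δ8) | CC(C)[Si](C(C)C)(C(C)C)OCC1=C(C(=O)OC)[C@@]2(C)C[C@@H](O)CC(C)(C)[C@@H]2CC1 | intermediate
16 | keto ester (C2 ketone, Δ8) | CC(C)[Si](C(C)C)(C(C)C)OCC1=C(C(=O)OC)[C@@]2(C)CC(=O)CC(C)(C)[C@@H]2CC1 | intermediate
17 | diol (C11 CH2OH, 2β-OH, C17 OTIPS, Δ8) | CC(C)[Si](C(C)C)(C(C)C)OCC1=C(CO)[C@@]2(C)C[C@H](O)CC(C)(C)[C@@H]2CC1 | intermediate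
18 | enal (C11 CHO, 2β-OH, C17 OTIPS, Δ8) | CC(C)[Si](C(C)C)(C(C)C)OCC1=C(C=O)[C@@]2(C)C[C@H](O)CC(C)(C)[C@@H]2CC1 | intermediate
19 | diene (C11=C12 vinyl on C9, 2β-OH, C17 OTIPS, Δ8) | CC(C)[Si](C(C)C)(C(C)C)OCC1=C(C=C)[C@@]2(C)C[C@H](O)CC(C)(C)[C@@H]2CC1 | intermediate
20 | methyl but-2-ynoate | CC#CC(=O)OC | starting material
21 | methyl (Z)-3-iodobut-2-enoate | C/C(I)=C/C(=O)OC | intermediate
22 | C12 9-BBN borane of 19 | CC(C)[Si](C(C)C)(C(C)C)OCC1=C(CCB3C4CCCC3CCC4)[C@@]2(C)C[C@H](O)CC(C)(C)[C@@H]2CC1 | intermediate
23 | methyl (13Z)-2β-hydroxy-17-(triisopropylsilyloxy)labda-8,13-dien-15-oate | CC(C)[Si](C(C)C)(C(C)C)OCC1=C(CC/C(C)=C\C(=O)OC)[C@@]2(C)C[C@H](O)CC(C)(C)[C@@H]2CC1 | intermediate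
24 | methyl (13Z)-2β,17-dihydroxylabda-8,13-dien-15-oate | OCC1=C(CC/C(C)=C\C(=O)OC)[C@@]2(C)C[C@H](O)CC(C)(C)[C@@H]2CC1 | intermediate
25 | C17 N-(2-nitrobenzenesulfonyl)-N'-isopropylidene hydrazine adduct | CC(C)=NN(CC1=C(CC/C(C)=C\C(=O)OC)[C@@]2(C)C[C@H](O)CC(C)(C)[C@@H]2CC1)S(=O)(=O)c1ccccc1[N+](=O)[O-] | intermediate
26 | C17 N-(2-nitrobenzenesulfonyl)hydrazine | NN(CC1=C(CC/C(C)=C\C(=O)OC)[C@@]2(C)C[C@H](O)CC(C)(C)[C@@H]2CC1)S(=O)(=O)c1ccccc1[N+](=O)[O-] | intermediate
27 | C17 allylic diazene | N=NCC1=C(CC/C(C)=C\C(=O)OC)[C@@]2(C)C[C@H](O)CC(C)(C)[C@@H]2CC1 | intermediate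
28 | methyl (13Z)-2β-hydroxylabda-8(17),13-dien-15-oate | C=C1CC[C@H]2C(C)(C)C[C@@H](O)C[C@]2(C)[C@H]1CC/C(C)=C\C(=O)OC | intermediate
29 | (13Z)-2β-hydroxylabda-8(17),13-dien-15-oic acid | C=C1CC[C@H]2C(C)(C)C[C@@H](O)C[C@]2(C)[C@H]1CC/C(C)=C\C(=O)O | intermediate
30 | mixed acetic anhydride of the 2β-acetoxy acid | C=C1CC[C@H]2C(C)(C)C[C@@H](OC(C)=O)C[C@]2(C)[C@H]1CC/C(C)=C\C(=O)OC(C)=O | intermediate
31 | (13Z)-2β-acetoxylabda-8(17),13-dien-15-oic acid | C=C1CC[C@H]2C(C)(C)C[C@@H](OC(C)=O)C[C@]2(C)[C@H]1CC/C(C)=C\C(=O)O | target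

Total step count: 21. Longest linear sequence: 18 steps (1–5, 8–15, 17–21).

Steps most likely to fail

Step 9. The cycloaddition may be outrun by the 1,5-hydrogen shift of the cis-methyl diene, by polymerisation of the ynoate or by slow decomposition, because the ester must reach its disfavoured s-cis rotamer and the alkyne is only singly activated. The fallback keeps the tether but doubles the activation and sets out from dienol 8. Half-saponification of commercial dimethyl acetylenedicarboxylate (1 equiv KOH, MeOH, 0 °C, then acid) gives monomethyl acetylenedicarboxylate F1. Steglich esterification of 8 with it gives the mixed but-2-ynedioate F2, which should cyclise near 80–110 °C, as the intermolecular additions of acetylenedicarboxylates to trimethylvinylcyclohexenes do, to the lactone methyl ester F3. Methanolysis gives the diene diester F4, hydrogenation over Pd/C the trans-fused diester F5, Dess–Martin oxidation the keto diester F6, and reduction with i-Bu2AlH the triol F7. Monosilylation of the less hindered C17 hydroxyl (TIPSCl, imidazole, −20 °C) returns to the route at diol 17.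

Step 19. The Mitsunobu displacement at the C17 carbinol, flanked by a tetrasubstituted alkene, may stall, or the diazene may deliver hydrogen to C9 with poor facial selectivity. The fallback sets out from 24: the primary allylic hydroxyl is converted selectively into the allylic methyl carbonate F8 (ClCO2Me, pyridine, 0 °C). Palladium-catalysed formate reduction (Pd(OAc)2, PBu3, HCO2NH4, dioxane, 80 °C) then transfers hydride from palladium to the more substituted allyl terminus C9 on the less hindered α face and moves the alkene to C8(17). It returns to the route at 28.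

Step 11. Hydrogen may add to C5 with poor facial selectivity, the allylic C17–O bond may undergo hydrogenolysis, or the skipped diene may migrate on the metal surface. The fallback goes from 14 directly to 15 by radical hydrogen-atom-transfer hydrogenation (Mn(dpm)3, dpm = 2,2,6,6-tetramethylheptane-3,5-dionate, trivalent manganese; PhSiH3, t-BuOOH, i-PrOH, 23 °C). The tertiary C5 radical is quenched under thermodynamic control to the trans ring fusion, no allyl–metal species is involved, and the hindered tetrasubstituted enoate should react far more slowly. No new compound is made (F0).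

Further compounds
F1 | step 9 | monomethyl acetylenedicarboxylate (4-methoxy-4-oxobut-2-ynoic acid) | COC(=O)C#CC(=O)O
F2 | step 9 | (R)-3,5,5-trimethyl-4-vinylcyclohex-3-en-1-yl methyl but-2-ynedioate | C=CC1=C(C)C[C@@H](OC(=O)C#CC(=O)OC)CC1(C)C
F3 | step 9 | tricyclic lactone with C17 as methyl ester (C5=C6, C8=C9, C11 carbonyl on the 2α oxygen) | COC(=O)C1=C2C(=O)O[C@H]3CC(C)(C)C(=CC1)[C@]2(C)C3
F4 | step 9 | dimethyl 2α-hydroxy-Δ5,Δ8-diene diester (C11 and C17 esters) | COC(=O)C1=C(C(=O)OC)[C@@]2(C)C[C@@H](O)CC(C)(C)C2=CC1
F5 | step 9 | trans-fused dimethyl 2α-hydroxy-Δ8 diester | COC(=O)C1=C(C(=O)OC)[C@@]2(C)C[C@@H](O)CC(C)(C)[C@@H]2CC1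
F6 | step 9 | trans-fused dimethyl 2-oxo-Δ8 diester | COC(=O)C1=C(C(=O)OC)[C@@]2(C)CC(=O)CC(C)(C)[C@@H]2CC1
F7 | step 9 | triol (2β-OH, C11 CH2OH, C17 CH2OH, Δ8) | OCC1=C(CO)[C@@]2(C)C[C@H](O)CC(C)(C)[C@@H]2CC1
F8 | step 19 | C17 allylic methyl carbonate of 24 | COC(=O)OCC1=C(CC/C(C)=C\C(=O)OC)[C@@]2(C)C[C@H](O)CC(C)(C)[C@@H]2CC1
F0 | step 11 | none | none
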